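**Plan**

1. Retrosynthetic cuts, in order: the C3–aroyl bond; the C1′–C2′ bond of both geranyl groups (one two-fold decarboxylative alkenylation of a 5,7-bis(carboxymethyl) core with a single (E)-C9 alkenylzinc); the prenyl alkene (metathesis of allyl); C7–H; C7–C8 (ring B); C1–allyl; C1–C2 (ring A); the two exocyclic C–C bonds at C5; C5–C9.
2. Forward order: γ-acylation of a 3-methoxycrotonate gives the chain C2–C3–C4–C5–C9–C1–C8; C5 is made quaternary by two alkylations; a Dieckmann closure forms ring A (C1–C2–C3–C4–C5–C9); C1 is allylated; ring B (C1–C8–C7–C6–C5–C9) is closed by forming C7–C8; the side chains and the aroyl group follow.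
3. Enabling feature: C8 is a CMe2 carbon on bridgehead C1, so it can arise as a tertiary radical by hydrogen-atom transfer to an isopropenyl group on C1. The C9 carbonyl of ring A holds that group and a but-2-ynoate arm on C5 in a 1,3-cis relationship, so the radical reaches the alkyne β-carbon C7 in 6-exo-dig mode and the bicyclo[3.3.1]nonane results.
4. Stereochemistry: C5 from an asymmetric phase-transfer alkylation; C1 from a ligand-controlled palladium allylation (a wrong C1 epimer cannot cyclise and is purged in the key step); C7 from exo-face copper hydride delivery to the exocyclic enoate, the endo face being covered by the C2–C3–C4 bridge; both geranyl alkenes are E from a zirconium-catalysed carboalumination.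

Key step: step 7

Remark: locants C1–C9 in the text are those of the bicyclo[3.3.1]nonane core of the target (C1 prenyl-bearing bridgehead, C2 C=O, C3 aroyl-bearing, C4 enol carbon, C5 geranyl-bearing bridgehead, C6 CH2, C7 CH, C8 CMe2, C9 bridging C=O; side-chain carbons primed). IUPAC names of acyclic and monocyclic intermediates carry their own locants. Commercial availability of 1, 2, 5, 8, 19 and 28 is assumed.

**Step 1**
Reactants: 1 methyl (2E)-3-methoxybut-2-enoate; 2 3-methylbut-2-enoyl chloride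
Product: 4 methyl (2E)-3-methoxy-7-methyl-5-oxoocta-2,6-dienoate, via lithium dienolate 3 (not isolated)
Conditions: LiN(i-Pr)2 (2.0 equiv), 1 (2.0 equiv), THF, −78 °C; then 2 (1.0 equiv), −78 °C; AcOH quench at −78 °C
Reagents that add atoms: none
Why: γ-Deprotonation of the vinylogous ester gives the 1,3-dimethoxydienolate, which is acylated at its γ-carbon by the acid chloride (vinylogous Claisen acylation), the second equivalent of dienolate taking up the acidic product proton and the cold quench preventing lactonisation to a 2-pyranone.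

**Step 2**
Reactants: 4 methyl (2E)-3-methoxy-7-methyl-5-oxoocta-2,6-dienoate; 5 tert-butyl bromoacetate
Product: 7 1-tert-butyl 6-methyl (4E)-4-methoxy-3-(3-methylbut-2-enoyl)hex-4-enedioate (racemic), via sodium enolate 6 (not isolated)
Conditions: NaH (1.0 equiv), THF, −20 °C; then 5 (1.0 equiv), −20 → 0 °C
Reagents that add atoms: none
Why: The C5 methylene between the ketone and the enol ether carbon is the most acidic site and its soft enolate is C-alkylated by the α-bromo ester (SN2), the bulky tert-butyl ester favouring monoalkylation.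

**Step 3**
Reactants: 7 1-tert-butyl 6-methyl (4E)-4-methoxy-3-(3-methylbut-2-enoyl)hex-4-enedioate; 8 3-bromoprop-1-yne
Product: 9 1-tert-butyl 6-methyl (3R,4E)-4-methoxy-3-(3-methylbut-2-enoyl)-3-(prop-2-yn-1-yl)hex-4-enedioate
Conditions: 8 (1.5 equiv), (S)-4,4-dibutyl-2,6-bis(3,4,5-trifluorophenyl)-4,5-dihydro-3H-dinaphtho[2,1-c:1′,2′-e]azepinium bromide (3 mol %), CsOH·H2O (2 equiv), toluene, −30 °C
Reagents that add atoms: none
Why: Asymmetric phase-transfer alkylation, in which the chiral quaternary ammonium cation pairs with the planar doubly stabilised enolate and exposes one face to SN2 attack on propargyl bromide, should set the quaternary C5 centre (3R in 9), the enantiomeric catalyst being the remedy if the sense of induction proves opposite.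

**Step 4**
Reactants: 9 1-tert-butyl 6-methyl (3R,4E)-4-methoxy-3-(3-methylbut-2-enoyl)-3-(prop-2-yn-1-yl)hex-4-enedioate
Product: 10 tert-butyl 2-[(1S)-2-hydroxy-6-methoxy-4-oxo-3-(prop-1-en-2-yl)-1-(prop-2-yn-1-yl)cyclohexa-2,5-dien-1-yl]acetate
Conditions: NaOMe (2.5 equiv), MeOH, 0 °C → rt; then 1 M HCl to pH 3
Reagents that add atoms: none
Why: In this Dieckmann-type condensation γ-deprotonation of the enone gives a dienolate whose α-carbon (C1) attacks the C2 methyl ester held cis on the C3=C4 bond (6-exo-trig), and formation of the enolate of the resulting 1,3-diketone drives closure of ring A, the tert-butyl ester being inert as a Claisen acceptor and the quaternary C5 centre carrying no acidic hydrogen.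

**Step 5**
Reactants: 10 tert-butyl 2-[(1S)-2-hydroxy-6-methoxy-4-oxo-3-(prop-1-en-2-yl)-1-(prop-2-yn-1-yl)cyclohexa-2,5-dien-1-yl]acetate
Product: 11 tert-butyl 2-[(1R,5R)-2-methoxy-4,6-dioxo-5-(prop-2-en-1-yl)-5-(prop-1-en-2-yl)-1-(prop-2-yn-1-yl)cyclohex-2-en-1-yl]acetate
Conditions: Pd2(dba)3·CHCl3 (2.5 mol %), trans-N,N′-bis[2-(diphenylphosphino)benzoyl]cyclohexane-1,2-diamine (7.5 mol %, enantiomer chosen for the C1 configuration of 11), allyl methyl carbonate (1.1 equiv), CH2Cl2, 0 °C
Reagents that add atoms: allyl methyl carbonate C=CCOC(=O)OC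
Why: In this Tsuji–Trost asymmetric allylic alkylation the methoxide released on ionisation deprotonates the acidic enol and the soft extended enolate attacks the π-allyl palladium complex at C1 under kinetic control, the chiral ligand pocket being relied on to place allyl trans to the propargyl arm, while a C1 epimer cannot close ring B in step 7 and is removed there, and the low temperature suppresses re-ionisation and the 3,3-shift of the 1,5-diene.

**Step 6**
Reactants: 11 tert-butyl 2-[(1R,5R)-2-methoxy-4,6-dioxo-5-(prop-2-en-1-yl)-5-(prop-1-en-2-yl)-1-(prop-2-yn-1-yl)cyclohex-2-en-1-yl]acetate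
Product: 13 methyl 4-[(1R,5R)-1-(2-tert-butoxy-2-oxoethyl)-2-methoxy-4,6-dioxo-5-(prop-2-en-1-yl)-5-(prop-1-en-2-yl)cyclohex-2-en-1-yl]but-2-ynoate, via cesium alkynoate 12 (not isolated)
Conditions: AgI (5 mol %), Cs2CO3 (1.5 equiv), CO2 (1 atm), DMF, 40 °C; then MeI (2 equiv), rt
Reagents that add atoms: carbon dioxide O=C=O; iodomethane CI
Why: Silver-catalysed C–H carboxylation of the terminal alkyne followed by O-methylation of the cesium carboxylate turns the propargyl arm into an electron-poor but-2-ynoate, the radical acceptor for the next step, without touching the non-enolisable diketone.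

**Step 7**
Reactants: 13 methyl 4-[(1R,5R)-1-(2-tert-butoxy-2-oxoethyl)-2-methoxy-4,6-dioxo-5-(prop-2-en-1-yl)-5-(prop-1-en-2-yl)cyclohex-2-en-1-yl]but-2-ynoate
Product: 14 methyl (2E)-2-[(1R,5R)-5-(2-tert-butoxy-2-oxoethyl)-4-methoxy-8,8-dimethyl-2,9-dioxo-1-(prop-2-en-1-yl)bicyclo[3.3.1]non-3-en-7-ylidene]acetate
Conditions: Fe(acac)3 (0.5 equiv), PhSiH3 (2.5 equiv), EtOH/ethylene glycol (5:1), 35 °C, degassed
Reagents that add atoms: none
Why: Proposed new method: an iron hydride formed from Fe(acac)3, PhSiH3 and ethanol should transfer a hydrogen atom to the CH2 terminus of the C1 isopropenyl group (Markovnikov HAT) to give the tertiary C8 radical, which adds to C7, the β-carbon of the but-2-ynoate arm, and the resulting α-ester vinyl radical is reduced by divalent iron and protonated by ethanol to the exocyclic enoate. The closest known reaction type is the iron-hydride HAT-initiated reductive coupling of alkenes with acrylate-type acceptors (Giese addition), here extended to an alkynoate acceptor in an intramolecular setting, with tin hydride radical cyclisations onto alkynoates as the classical counterpart. Ring B (C1–C8–C7–C6–C5–C9) closes in 6-exo-dig mode and thereby forms the C7–C8 bond, the quaternary C8 centre and the bicyclo[3.3.1]nonane. No new stereocentre arises at C7 (it stays trigonal) or at C8 (two methyl groups), while the bridgehead configurations at C1 and C5 are carried over from 13, closure being possible only because the C1 isopropenyl and C5 butynoate groups are cis across the C9 carbonyl. The step needs HAT to the 1,1-disubstituted alkene rather than to the allyl group (tertiary versus secondary radical) and attack at C7 rather than at C1′ (the ester polarises the alkyne towards the nucleophilic radical and a six-membered ring forms faster than a seven-membered one). The product enoate is electron-poor and should resist further HAT, which an exocyclic methylene from an unactivated alkyne would not.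

**Step 8**
Reactants: 14 methyl (2E)-2-[(1R,5R)-5-(2-tert-butoxy-2-oxoethyl)-4-methoxy-8,8-dimethyl-2,9-dioxo-1-(prop-2-en-1-yl)bicyclo[3.3.1]non-3-en-7-ylidene]acetate
Product: 15 tert-butyl 2-[(1R,5R,7R)-4-methoxy-7-(2-methoxy-2-oxoethyl)-8,8-dimethyl-2,9-dioxo-1-(prop-2-en-1-yl)bicyclo[3.3.1]non-3-en-5-yl]acetate
Conditions: Cu(OAc)2·H2O (5 mol %), 1,2-bis(diphenylphosphino)benzene (5 mol %), (EtO)2MeSiH (3 equiv), t-BuOH (3 equiv), toluene, rt
Reagents that add atoms: none
Why: In this copper hydride conjugate reduction the ligated Cu–H should deliver hydride to the β-carbon C7 from the exo (convex) face, because the endo face of the exocyclic alkene is covered by the C2–C3–C4 bridge of ring A, so that H ends exo and the CH2CO2Me group endo (7R) from either alkene isomer of 14, while isolated alkenes, the push–pull vinylogous ester and the hindered C9 ketone are not reduced.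

**Step 9**
Reactants: 15 tert-butyl 2-[(1R,5R,7R)-4-methoxy-7-(2-methoxy-2-oxoethyl)-8,8-dimethyl-2,9-dioxo-1-(prop-2-en-1-yl)bicyclo[3.3.1]non-3-en-5-yl]acetate
Product: 17 2,2′-[(1R,5R,7R)-4-methoxy-8,8-dimethyl-2,9-dioxo-1-(prop-2-en-1-yl)bicyclo[3.3.1]non-3-ene-5,7-diyl]diacetic acid, via mono-acid 16 (not isolated)
Conditions: LiOH·H2O (3 equiv), THF/H2O (3:1), 0 °C → rt; 1 M HCl, extraction; then CF3CO2H/CH2Cl2 (1:4), 0 °C → rt
Reagents that add atoms: lithium hydroxide [Li+].[OH-]
Why: Saponification of the unhindered primary methyl ester (the vinylogous methyl ester should survive the mild base) followed by acidolysis of the tert-butyl ester with loss of isobutene gives the diacid at a stage where the only alkene is the acid-stable allyl group.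

**Step 10**
Reactants: 17 2,2′-[(1R,5R,7R)-4-methoxy-8,8-dimethyl-2,9-dioxo-1-(prop-2-en-1-yl)bicyclo[3.3.1]non-3-ene-5,7-diyl]diacetic acid
Product: 18 2,2′-[(1R,5R,7R)-4-methoxy-8,8-dimethyl-1-(3-methylbut-2-en-1-yl)-2,9-dioxobicyclo[3.3.1]non-3-ene-5,7-diyl]diacetic acid
Conditions: second-generation Grubbs catalyst RuCl2(=CHPh)(H2IMes)(PCy3) (5 mol %), 2-methylbut-2-ene/CH2Cl2 (1:2), 40 °C
Reagents that add atoms: 2-methylbut-2-ene CC=C(C)C
Why: Olefin cross-metathesis of the monosubstituted allyl group with excess 2-methylbut-2-ene converts it into the prenyl group with loss of propene, a reaction that tolerates free carboxylic acids and hindered ketones.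

**Step 11**
Reactants: 19 6-methylhept-5-en-2-one
Product: 21 6-methylhept-5-en-1-yne, via enol phosphate 20 (not isolated)
Conditions: LiN(i-Pr)2 (1.05 equiv), THF, −78 °C; ClP(O)(OEt)2, −78 °C → rt; then LiN(i-Pr)2 (2.2 equiv), −78 °C → rt; aq. NH4Cl
Reagents that add atoms: none
Why: The kinetic enolate of the methyl ketone is O-phosphorylated and the enol phosphate undergoes base-induced β-elimination to the terminal alkyne (ketone-to-alkyne conversion via the enol phosphate).

**Step 12**
Reactants: 21 6-methylhept-5-en-1-yne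
Product: 23 (1E)-1-iodo-2,6-dimethylhepta-1,5-diene, via alkenylalane 22 (not isolated)
Conditions: Me3Al (2.0 equiv), Cp2ZrCl2 (0.2 equiv), CH2Cl2, 0 °C → rt; then I2 (1.2 equiv), THF, −30 → 0 °C
Reagents that add atoms: trimethylaluminium C[Al](C)C; iodine [I][I]
Why: Zirconium-catalysed carboalumination (Negishi) adds methyl and aluminium syn across the terminal alkyne with aluminium at the terminus, and iodinolysis with retention gives the (E)-alkenyl iodide that carries the future C2′=C3′ geometry of both geranyl groups.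

**Step 13**
Reactants: 18 2,2′-[(1R,5R,7R)-4-methoxy-8,8-dimethyl-1-(3-methylbut-2-en-1-yl)-2,9-dioxobicyclo[3.3.1]non-3-ene-5,7-diyl]diacetic acid; 23 (1E)-1-iodo-2,6-dimethylhepta-1,5-diene
Product: 27 (1R,5S,7S)-5,7-bis[(2E)-3,7-dimethylocta-2,6-dien-1-yl]-4-methoxy-8,8-dimethyl-1-(3-methylbut-2-en-1-yl)bicyclo[3.3.1]non-3-ene-2,9-dione, via alkenyllithium 24 (not isolated), via alkenylzinc chloride 25 (not isolated), via bis(N-acyloxyphthalimide) 26 (not isolated)
Conditions: 23 (5 equiv), t-BuLi (10 equiv), Et2O, −78 °C; ZnCl2 (5.5 equiv), THF, −78 °C → rt; separately 18, N-hydroxyphthalimide (2.2 equiv), i-PrN=C=N-i-Pr (2.2 equiv), CH2Cl2, rt; then Ni(acac)2 (20 mol %), 2,2′-bipyridine (20 mol %), THF/DMF, rt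
Reagents that add atoms: none
Why: In this nickel-catalysed decarboxylative alkenylation of redox-active esters, single-electron reduction of each N-acyloxyphthalimide by low-valent nickel releases CO2 and a primary alkyl radical (C5–CH2 and C7–CH2) that is captured by the alkenylnickel species, and reductive elimination forms both C1′–C2′ bonds with retention of the (E)-alkene geometry, the stereocentres not being involved (the descriptors at C5 and C7 change through priority only).

**Step 14**
Reactants: 28 3,4-dihydroxybenzoic acid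
Product: 29 tert-butyldimethylsilyl 3,4-bis[(tert-butyldimethylsilyl)oxy]benzoate
Conditions: t-BuMe2SiCl (3.5 equiv), imidazole (7 equiv), DMF, rt
Reagents that add atoms: tert-butyldimethylsilyl chloride CC(C)(C)[Si](C)(C)Cl
Why: Imidazole-promoted silylation converts both phenols into silyl ethers and the carboxylic acid into its silyl ester.

**Step 15**
Reactants: 29 tert-butyldimethylsilyl 3,4-bis[(tert-butyldimethylsilyl)oxy]benzoate
Product: 30 3,4-bis[(tert-butyldimethylsilyl)oxy]benzoyl chloride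
Conditions: (COCl)2 (1.2 equiv), DMF (cat.), CH2Cl2, 0 °C → rt
Reagents that add atoms: oxalyl chloride ClC(=O)C(=O)Cl
Why: The silyl ester is converted directly into the acid chloride by the chloroiminium (Vilsmeier) reagent under neutral conditions, so the aryl silyl ethers are never exposed to HCl.

**Step 16**
Reactants: 27 (1R,5S,7S)-5,7-bis[(2E)-3,7-dimethylocta-2,6-dien-1-yl]-4-methoxy-8,8-dimethyl-1-(3-methylbut-2-en-1-yl)bicyclo[3.3.1]non-3-ene-2,9-dione; 30 3,4-bis[(tert-butyldimethylsilyl)oxy]benzoyl chloride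
Product: 32 (1S,5S,7S)-3-{3,4-bis[(tert-butyldimethylsilyl)oxy]benzoyl}-5,7-bis[(2E)-3,7-dimethylocta-2,6-dien-1-yl]-4-methoxy-8,8-dimethyl-1-(3-methylbut-2-en-1-yl)bicyclo[3.3.1]non-3-ene-2,9-dione, via C3-lithio derivative 31 (not isolated)
Conditions: Li(TMP) (1.5 equiv), THF, −78 °C; then 30 (1.5 equiv), −78 → −40 °C
Reagents that add atoms: none
Why: The vinylic C3–H between the C2 carbonyl and the C4 methoxy group is the only acidic position (neither C9 nor C2 has an α-hydrogen), so the hindered amide base gives the C3 vinyllithium, which is C-acylated by the aroyl chloride (directed vinylic lithiation and acylation of a bicyclic vinylogous ester).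

**Step 17**
Reactants: 32 (1S,5S,7S)-3-{3,4-bis[(tert-butyldimethylsilyl)oxy]benzoyl}-5,7-bis[(2E)-3,7-dimethylocta-2,6-dien-1-yl]-4-methoxy-8,8-dimethyl-1-(3-methylbut-2-en-1-yl)bicyclo[3.3.1]non-3-ene-2,9-dione
Product: 33 oblongifolin D [(1S,5S,7S)-3-(3,4-dihydroxybenzoyl)-5,7-bis[(2E)-3,7-dimethylocta-2,6-dien-1-yl]-4-hydroxy-8,8-dimethyl-1-(3-methylbut-2-en-1-yl)bicyclo[3.3.1]non-3-ene-2,9-dione]
Conditions: LiOH (2 M aq., 10 equiv), 1,4-dioxane, 90 °C, argon, degassed; then 1 M HCl to pH 3
Reagents that add atoms: lithium hydroxide [Li+].[OH-]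
Why: Hydroxide adds to C4 of the doubly activated β-methoxy enone and expels methoxide (vinylogous ester hydrolysis) and also cleaves both aryl silyl ethers at silicon, which frees the enolised triketone and the catechol in one operation without risk to the stereocentres (C1 and C5 are quaternary bridgeheads and C7 is not α to a carbonyl).

**Compound list**

1 | methyl (2E)-3-methoxybut-2-enoate | CO/C(C)=C/C(=O)OC | starting material
2 | 3-methylbut-2-enoyl chloride | CC(C)=CC(=O)Cl | starting material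
3 | lithium 1,3-dimethoxybuta-1,3-dien-1-olate (dienolate of 1) | C=C(OC)C=C(OC)O[Li] | intermediate (not isolated)
4 | methyl (2E)-3-methoxy-7-methyl-5-oxoocta-2,6-dienoate | CO/C(CC(=O)C=C(C)C)=C/C(=O)OC | intermediate
5 | tert-butyl bromoacetate | CC(C)(C)OC(=O)CBr | starting material
6 | sodium enolate of 4 (C5=C9 enolate) | CO/C(C=C(O[Na])C=C(C)C)=C/C(=O)OC | intermediate (not isolated)
7 | 1-tert-butyl 6-methyl (4E)-4-methoxy-3-(3-methylbut-2-enoyl)hex-4-enedioate (racemic) | CO/C(=C/C(=O)OC)C(CC(=O)OC(C)(C)C)C(=O)C=C(C)C | intermediate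
8 | 3-bromoprop-1-yne | C#CCBr | starting material
9 | 1-tert-butyl 6-methyl (3R,4E)-4-methoxy-3-(3-methylbut-2-enoyl)-3-(prop-2-yn-1-yl)hex-4-enedioate | C#CC[C@](/C(OC)=C\C(=O)OC)(CC(=O)OC(C)(C)C)C(=O)C=C(C)C | intermediate
10 | tert-butyl 2-[(1S)-2-hydroxy-6-methoxy-4-oxo-3-(prop-1-en-2-yl)-1-(prop-2-yn-1-yl)cyclohexa-2,5-dien-1-yl]acetate (enol tautomer shown) | C#CC[C@]1(CC(=O)OC(C)(C)C)C(O)=C(C(C)=C)C(=O)C=C1OC | intermediate
11 | tert-butyl 2-[(1R,5R)-2-methoxy-4,6-dioxo-5-(prop-2-en-1-yl)-5-(prop-1-en-2-yl)-1-(prop-2-yn-1-yl)cyclohex-2-en-1-yl]acetate (isopropenyl cis to propargyl) | C#CC[C@]1(CC(=O)OC(C)(C)C)C(=O)[C@@](CC=C)(C(=O)C=C1OC)C(C)=C | intermediate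
12 | cesium 4-[(1R,5R)-1-(2-tert-butoxy-2-oxoethyl)-2-methoxy-4,6-dioxo-5-(prop-2-en-1-yl)-5-(prop-1-en-2-yl)cyclohex-2-en-1-yl]but-2-ynoate | [Cs+].[O-]C(=O)C#CC[C@]1(CC(=O)OC(C)(C)C)C(=O)[C@@](CC=C)(C(=O)C=C1OC)C(C)=C | intermediate (not isolated)
13 | methyl 4-[(1R,5R)-1-(2-tert-butoxy-2-oxoethyl)-2-methoxy-4,6-dioxo-5-(prop-2-en-1-yl)-5-(prop-1-en-2-yl)cyclohex-2-en-1-yl]but-2-ynoate | COC(=O)C#CC[C@]1(CC(=O)OC(C)(C)C)C(=O)[C@@](CC=C)(C(=O)C=C1OC)C(C)=C | intermediate
14 | methyl (2E)-2-[(1R,5R)-5-(2-tert-butoxy-2-oxoethyl)-4-methoxy-8,8-dimethyl-2,9-dioxo-1-(prop-2-en-1-yl)bicyclo[3.3.1]non-3-en-7-ylidene]acetate | COC(=O)/C=C1\C[C@]2(CC(=O)OC(C)(C)C)C(=O)[C@@](CC=C)(C(=O)C=C2OC)C1(C)C | intermediate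
15 | tert-butyl 2-[(1R,5R,7R)-4-methoxy-7-(2-methoxy-2-oxoethyl)-8,8-dimethyl-2,9-dioxo-1-(prop-2-en-1-yl)bicyclo[3.3.1]non-3-en-5-yl]acetate (C7 side chain endo) | COC(=O)C[C@H]1C[C@]2(CC(=O)OC(C)(C)C)C(=O)[C@@](CC=C)(C(=O)C=C2OC)C1(C)C | intermediate
16 | [(1R,5R,7R)-5-(2-tert-butoxy-2-oxoethyl)-4-methoxy-8,8-dimethyl-2,9-dioxo-1-(prop-2-en-1-yl)bicyclo[3.3.1]non-3-en-7-yl]acetic acid | OC(=O)C[C@H]1C[C@]2(CC(=O)OC(C)(C)C)C(=O)[C@@](CC=C)(C(=O)C=C2OC)C1(C)C | intermediate (not isolated)
17 | 2,2′-[(1R,5R,7R)-4-methoxy-8,8-dimethyl-2,9-dioxo-1-(prop-2-en-1-yl)bicyclo[3.3.1]non-3-ene-5,7-diyl]diacetic acid | OC(=O)C[C@H]1C[C@]2(CC(=O)O)C(=O)[C@@](CC=C)(C(=O)C=C2OC)C1(C)C | intermediate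
18 | 2,2′-[(1R,5R,7R)-4-methoxy-8,8-dimethyl-1-(3-methylbut-2-en-1-yl)-2,9-dioxobicyclo[3.3.1]non-3-ene-5,7-diyl]diacetic acid | OC(=O)C[C@H]1C[C@]2(CC(=O)O)C(=O)[C@@](CC=C(C)C)(C(=O)C=C2OC)C1(C)C | intermediate
19 | 6-methylhept-5-en-2-one | CC(=O)CCC=C(C)C | starting material
20 | diethyl 6-methylhepta-1,5-dien-2-yl phosphate | C=C(CCC=C(C)C)OP(=O)(OCC)OCC | intermediate (not isolated)
21 | 6-methylhept-5-en-1-yne | C#CCCC=C(C)C | intermediate
22 | [(1E)-2,6-dimethylhepta-1,5-dien-1-yl]dimethylalane | C[Al](C)/C=C(\C)CCC=C(C)C | intermediate (not isolated)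
23 | (1E)-1-iodo-2,6-dimethylhepta-1,5-diene | I/C=C(\C)CCC=C(C)C | intermediate
24 | [(1E)-2,6-dimethylhepta-1,5-dien-1-yl]lithium | [Li]/C=C(\C)CCC=C(C)C | intermediate (not isolated)
25 | chloro[(1E)-2,6-dimethylhepta-1,5-dien-1-yl]zinc | Cl[Zn]/C=C(\C)CCC=C(C)C | intermediate (not isolated)
26 | bis(1,3-dioxo-1,3-dihydro-2H-isoindol-2-yl) 2,2′-[(1R,5R,7R)-4-methoxy-8,8-dimethyl-1-(3-methylbut-2-en-1-yl)-2,9-dioxobicyclo[3.3.1]non-3-ene-5,7-diyl]diacetate | O=C1c2ccccc2C(=O)N1OC(=O)C[C@H]1C[C@]2(CC(=O)ON3C(=O)c4ccccc4C3=O)C(=O)[C@@](CC=C(C)C)(C(=O)C=C2OC)C1(C)C | intermediate (not isolated)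
27 | (1R,5S,7S)-5,7-bis[(2E)-3,7-dimethylocta-2,6-dien-1-yl]-4-methoxy-8,8-dimethyl-1-(3-methylbut-2-en-1-yl)bicyclo[3.3.1]non-3-ene-2,9-dione | CC(C)=CCC/C(C)=C/C[C@H]1C[C@]2(C/C=C(\C)CCC=C(C)C)C(=O)[C@@](CC=C(C)C)(C(=O)C=C2OC)C1(C)C | intermediate
28 | 3,4-dihydroxybenzoic acid | OC(=O)c1ccc(O)c(O)c1 | starting material
29 | tert-butyldimethylsilyl 3,4-bis[(tert-butyldimethylsilyl)oxy]benzoate | CC(C)(C)[Si](C)(C)OC(=O)c1ccc(O[Si](C)(C)C(C)(C)C)c(O[Si](C)(C)C(C)(C)C)c1 | intermediate
30 | 3,4-bis[(tert-butyldimethylsilyl)oxy]benzoyl chloride | ClC(=O)c1ccc(O[Si](C)(C)C(C)(C)C)c(O[Si](C)(C)C(C)(C)C)c1 | intermediate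
31 | C3-lithio derivative of 27 | CC(C)=CCC/C(C)=C/C[C@H]1C[C@]2(C/C=C(\C)CCC=C(C)C)C(=O)[C@@](CC=C(C)C)(C(=O)C([Li])=C2OC)C1(C)C | intermediate (not isolated)
32 | (1S,5S,7S)-3-{3,4-bis[(tert-butyldimethylsilyl)oxy]benzoyl}-5,7-bis[(2E)-3,7-dimethylocta-2,6-dien-1-yl]-4-methoxy-8,8-dimethyl-1-(3-methylbut-2-en-1-yl)bicyclo[3.3.1]non-3-ene-2,9-dione | CC(C)=CCC/C(C)=C/C[C@H]1C[C@]2(C/C=C(\C)CCC=C(C)C)C(=O)[C@@](CC=C(C)C)(C(=O)C(C(=O)c3ccc(O[Si](C)(C)C(C)(C)C)c(O[Si](C)(C)C(C)(C)C)c3)=C2OC)C1(C)C | intermediate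
33 | oblongifolin D | CC(C)=CCC/C(C)=C/C[C@H]1C[C@]2(C/C=C(\C)CCC=C(C)C)C(=O)[C@@](CC=C(C)C)(C(=O)C(C(=O)c3ccc(O)c(O)c3)=C2O)C1(C)C | target

**Step count and risks**

Total: 17 steps (13 in the main line, 2 for the alkenyl iodide 23, 2 for the aroyl chloride 30). Longest linear sequence: 13 steps (steps 1–10, 13, 16, 17).

Steps most likely to fail:

Step 7 (proposed new method). The tertiary C8 radical may be reduced to an isopropyl group, or rearrange by 1,2-acyl shift onto the C2 or C9 carbonyl (Dowd–Beckwith type), before it cyclises; hydrogen-atom transfer may also go to the allyl group. The fallback uses known chemistry and runs from 13 back to 14. Cobalt-catalysed radical Markovnikov hydrochlorination of the isopropenyl group (Co(BF4)2·6H2O, Schiff-base ligand, PhSiH3, TsCl, t-BuOOH, EtOH, rt) gives the tertiary chloride F1 as a discrete radical precursor. Slow addition of Bu3SnH with AIBN in benzene at 80 °C then runs the 6-exo-dig cyclisation onto the alkynoate as a tin hydride chain at low hydride concentration, which lengthens the radical lifetime, and gives 14.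

Step 13. The two-fold coupling may stop halfway. The hindered C5–CH2 radical (neopentyl, β to the C9 ketone) or the endo C7–CH2 radical, which can swing over the C3=C4 bond, may be reduced, rearrange or add transannularly before nickel captures it. The fallback runs from 18 to 27 and forms the C–C bonds by two-electron transmetalation instead. Coupling of 18 with 1-hydroxypyridine-2(1H)-thione (dicyclohexylcarbodiimide, CH2Cl2, dark) gives the bis(thiohydroxamate) ester F2. Photolysis in the presence of CHI3 (Barton iododecarboxylation, where fast iodine-atom transfer outruns rearrangement) gives the bis(iodomethyl) compound F3. Zinc insertion (Zn dust, LiCl, THF, 40 °C) gives the bis(alkylzinc iodide) F4, and Negishi coupling with 23 (PdCl2(dppf), THF, rt) gives 27.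

Step 3. The chiral cation may discriminate poorly between the faces of the acyclic, conformationally mobile enolate, so that C5 is formed with low enantiomeric purity; the enolate may also lactonise onto the C2 ester to a 2-pyranone. The fallback runs from 7 to 9. Alkylation without chiral catalyst (Cs2CO3, 8, DMF, 0 °C) gives 9 together with its enantiomer F5, and the two are separated by preparative chromatography on a chiral stationary phase (supercritical CO2/MeOH). Compound 9 re-enters at step 4.

**Further compounds**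

F1 | step 7 | methyl 4-[(1R,5R)-1-(2-tert-butoxy-2-oxoethyl)-5-(2-chloropropan-2-yl)-2-methoxy-4,6-dioxo-5-(prop-2-en-1-yl)cyclohex-2-en-1-yl]but-2-ynoate | COC(=O)C#CC[C@]1(CC(=O)OC(C)(C)C)C(=O)[C@@](CC=C)(C(=O)C=C1OC)C(C)(C)Cl
F2 | step 13 | bis(2-thioxopyridin-1(2H)-yl) diester of 18 (configuration as in 18) | S=C1C=CC=CN1OC(=O)C[C@H]1C[C@]2(CC(=O)ON3C=CC=CC3=S)C(=O)[C@@](CC=C(C)C)(C(=O)C=C2OC)C1(C)C
F3 | step 13 | 5,7-bis(iodomethyl)-4-methoxy-8,8-dimethyl-1-(3-methylbut-2-en-1-yl)bicyclo[3.3.1]non-3-ene-2,9-dione (configuration as in 18) | IC[C@H]1C[C@]2(CI)C(=O)[C@@](CC=C(C)C)(C(=O)C=C2OC)C1(C)C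
F4 | step 13 | bis(alkylzinc iodide) derived from F3 | I[Zn]C[C@H]1C[C@]2(C[Zn]I)C(=O)[C@@](CC=C(C)C)(C(=O)C=C2OC)C1(C)C
F5 | step 3 | 1-tert-butyl 6-methyl (3S,4E)-4-methoxy-3-(3-methylbut-2-enoyl)-3-(prop-2-yn-1-yl)hex-4-enedioate (enantiomer of 9) | C#CC[C@@](/C(OC)=C\C(=O)OC)(CC(=O)OC(C)(C)C)C(=O)C=C(C)C
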